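**Plan**
- Retrosynthesis: the homofarnesyl chain is cut between its second and third carbon (B-alkyl Suzuki–Miyaura; a vinyl group on the quaternary ring carbon is the anchor). The hydroxypropyl chain is cut two carbons from its oxygen (alkyllithium plus oxirane), and the enal is taken back to a silyl-protected allylic alcohol.
- The cyclohexane is then cut at the two ring bonds that flank the pair "ring C bearing the exocyclic C=C(CH3)CHO / ring CH bearing the side chain". This is a [4+2] retron.
- Enabling feature: these two ring carbons are the central and a terminal carbon of a 1,2-diene (an allenoate). The other four ring carbons (quaternary C(CH3)(chain), CH(CH3), CH2, CH2) are one diene half of the C2-symmetric (3Z)-3,4-dimethylhexa-1,3,5-triene, and the unused vinyl group stays on the quaternary carbon.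
- Forward: triene plus enantioenriched allenoate closes the only ring. Ester reduction, chain coupling, ring-olefin hydrogenation, two-carbon homologation, desilylation and allylic oxidation follow.
- Stereochemistry: the allene axis (from (S)-2-methylglycidol by anti SN2′ carbonylation) sets the ring CH stereocenter and the (Z) exocyclic olefin. The (Z) triene geometry plus endo addition sets the quaternary center. Hydroxyl-directed hydrogenation sets the CH(CH3) center. The chain (E) olefins come from geranylacetone and syn-carboalumination.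

Key step: step 9

Remark: the palladium-catalysed alkoxycarbonylation of the ethynyl oxirane is taken to follow the usual anti SN2′ course; this fixes the choice of the (S) epoxide.

**Route**

Step 1
Reactants: 1 but-2-yne
Product: 2 (2Z)-2,3-bis(4,4,5,5-tetramethyl-1,3,2-dioxaborolan-2-yl)but-2-ene
Conditions: B2pin2, Pt(PPh3)4 (3 mol%), DMF, 80 °C, sealed tube
Reagents that add atoms: bis(pinacolato)diboron CC1(C)OB(OC1(C)C)B1OC(C)(C)C(C)(C)O1
Why: Platinum-catalysed diboration of an internal alkyne is a syn addition, so both boryl groups end up on the same side and the (Z) geometry of the tetrasubstituted olefin is fixed.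

Step 2
Reactants: 2 (2Z)-2,3-bis(pinacolboryl)but-2-ene
Product: 4 (3Z)-3,4-dimethylhexa-1,3,5-triene, via monovinyl boronate 3 (not isolated)
Conditions: vinyl bromide (2.5 equiv), Pd(dppf)Cl2 (5 mol%), K3PO4 (aq), dioxane, 70 °C, sealed tube; volatile product kept as a pentane/CH2Cl2 solution
Reagents that add atoms: vinyl bromide C=CBr
Why: Twofold Suzuki–Miyaura coupling proceeds with retention at both C–B bonds, so the two vinyl groups should end up cis on the central double bond.

Step 3
Reactants: 5 (S)-2-methylglycidol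
Product: 6 (R)-2-methyloxirane-2-carbaldehyde
Conditions: TEMPO (10 mol%), PhI(OAc)2, CH2Cl2, 0 °C → rt; solution used directly
Reagents that add atoms: none
Why: Nitroxyl-catalysed oxidation stops at the aldehyde and leaves the epoxide and its quaternary stereocenter (no α-hydrogen) untouched; the descriptor changes only because the CIP priorities change.

Step 4
Reactants: 6 (R)-2-methyloxirane-2-carbaldehyde
Product: 7 (S)-2-ethynyl-2-methyloxirane
Conditions: dimethyl (1-diazo-2-oxopropyl)phosphonate, K2CO3, MeOH, 0 °C → rt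
Reagents that add atoms: dimethyl (1-diazo-2-oxopropyl)phosphonate CC(=O)C(=[N+]=[N-])P(=O)(OC)OC
Why: Ohira–Bestmann homologation converts the non-enolisable aldehyde into the terminal alkyne under mild carbonate conditions without touching the stereocenter.

Step 5
Reactants: 7 (S)-2-ethynyl-2-methyloxirane
Product: 8 methyl (S)-5-hydroxy-4-methylpenta-2,3-dienoate
Conditions: Pd2(dba)3·CHCl3 (2 mol%), PPh3 (8 mol%), CO (20 atm), MeOH–THF, 25 °C, short reaction time
Reagents that add atoms: carbon monoxide [C-]#[O+]; methanol CO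
Why: Zerovalent palladium attacks the alkyne terminus anti to the propargylic C–O bond (SN2′) and CO insertion/methanolysis occurs with retention, so the central chirality of the epoxide should be transferred to the (S) allene axis (alkoxycarbonylation of a propargylic oxirane).

Step 6
Reactants: 8 methyl (S)-5-hydroxy-4-methylpenta-2,3-dienoate
Product: 9 methyl (S)-5-[(tert-butyldiphenylsilyl)oxy]-4-methylpenta-2,3-dienoate
Conditions: TBDPSCl, imidazole, CH2Cl2, 0 °C
Reagents that add atoms: tert-butylchlorodiphenylsilane CC(C)(C)[Si](Cl)(c1ccccc1)c1ccccc1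
Why: Standard silylation of the primary alcohol; the bulky silyloxymethyl group also enlarges the size difference between the two substituents of the distal allene carbon that is used in step 9.

Step 7
Reactants: 10 (5E)-6,10-dimethylundeca-5,9-dien-2-one (geranylacetone)
Product: 12 (5E)-6,10-dimethylundeca-5,9-dien-1-yne, via enol phosphate 11 (not isolated)
Conditions: LDA, THF, −78 °C; ClP(O)(OEt)2; then LDA (2.3 equiv), −78 °C → rt
Reagents that add atoms: none
Why: Kinetic enolisation on the methyl side, O-phosphorylation and elimination with LDA turn the methyl ketone into the terminal alkyne without touching the (E) olefin (enol phosphate elimination).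

Step 8
Reactants: 12 (5E)-6,10-dimethylundeca-5,9-dien-1-yne
Product: 14 (1E,5E)-1-iodo-2,6,10-trimethylundeca-1,5,9-triene, via alkenylalane 13 (not isolated)
Conditions: Me3Al, Cp2ZrCl2 (25 mol%), CH2Cl2, rt; then I2, THF, −30 °C
Reagents that add atoms: trimethylaluminium C[Al](C)C; iodine II
Why: Zirconium-catalysed syn-carboalumination puts methyl and aluminium cis across the alkyne and iodinolysis occurs with retention, giving the (E) trisubstituted vinyl iodide (Negishi carboalumination).

Step 9
Reactants: 4 (3Z)-3,4-dimethylhexa-1,3,5-triene; 9 methyl (S)-5-[(tert-butyldiphenylsilyl)oxy]-4-methylpenta-2,3-dienoate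
Product: 15 methyl (1R,2S,6Z)-6-[1-(tert-butyldiphenylsilyloxy)propan-2-ylidene]-2,3-dimethyl-2-vinylcyclohex-3-ene-1-carboxylate
Conditions: Me2AlCl (1.2 equiv), 4 (3 equiv), CH2Cl2, −78 → −30 °C
Reagents that add atoms: none
Why: The Lewis acid lowers the LUMO of the ester-conjugated 2,3-double bond of 9, and the s-cis diene unit of 4 (either half of the C2-symmetric triene gives the same adduct) adds across it in a concerted but asynchronous [4π+2π] cycloaddition in which the unsubstituted CH2 terminus bonds first to the central allene carbon and the fully substituted terminus then closes onto the ester-bearing carbon. The closest known reaction type is the Lewis-acid-promoted Diels–Alder reaction of 2,3-allenoates with acyclic dienes with axial-to-central chirality transfer. The cyclohexene is closed by an intermolecular suprafacial–suprafacial cycloaddition through an endo transition state, not by a tethered cyclization. The CH(CO2Me) stereocenter and the (Z) geometry of the exocyclic olefin are both controlled by the allene axis, because the diene approaches the face syn to the methyl and anti to the CH2OTBDPS group of the distal allene carbon; the quaternary center is controlled by the (Z) geometry of the triene (methyl outside, vinyl inside) together with the endo orientation of the ester, which places CO2Me cis to the methyl group. The step needs chemoselectivity for the conjugated allene bond (the only one in the LUMO), ortho regioselectivity (largest HOMO coefficient at the CH2 terminus, largest LUMO coefficient at the central allene carbon) and endo selectivity (secondary orbital overlap, and only hydrogen then faces the inside vinyl group).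

Step 10
Reactants: 15 Diels–Alder adduct (methyl ester)
Product: 16 [(1R,2S,6Z)-6-[1-(tert-butyldiphenylsilyloxy)propan-2-ylidene]-2,3-dimethyl-2-vinylcyclohex-3-en-1-yl]methanol
Conditions: DIBAL-H (2.5 equiv), CH2Cl2, −78 → 0 °C; Rochelle salt
Reagents that add atoms: none
Why: Hydride reduction of the ester to the primary alcohol, done directly after step 9 so that the epimerisable α-hydrogen of the β,γ-unsaturated ester never meets a base.

Step 11
Reactants: 16 vinyl alcohol; 14 (1E,5E)-1-iodo-2,6,10-trimethylundeca-1,5,9-triene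
Product: 18 [(1R,2S,6Z)-6-[1-(tert-butyldiphenylsilyloxy)propan-2-ylidene]-2,3-dimethyl-2-[(3E,7E)-4,8,12-trimethyltrideca-3,7,11-trien-1-yl]cyclohex-3-en-1-yl]methanol, via B-alkyl borane 17 (not isolated)
Conditions: 9-BBN (2.2 equiv), THF, rt; then 14, Pd(dppf)Cl2 (5 mol%), AsPh3, Cs2CO3, DMF–H2O, rt
Reagents that add atoms: none
Why: 9-BBN hydroborates only the monosubstituted vinyl group at its terminus, and the B-alkyl borane couples with the vinyl iodide with retention of the (E) geometry (B-alkyl Suzuki–Miyaura coupling).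

Step 12
Reactants: 18 cyclohexenyl methanol with complete side chain
Product: 19 [(1S,2R,3R,6Z)-6-[1-(tert-butyldiphenylsilyloxy)propan-2-ylidene]-2,3-dimethyl-2-[(3E,7E)-4,8,12-trimethyltrideca-3,7,11-trien-1-yl]cyclohexyl]methanol
Conditions: [Rh(nbd)(dppb)]BF4 (10 mol%), H2 (55 atm), CH2Cl2, 25 °C
Reagents that add atoms: none
Why: The cationic rhodium catalyst binds the primary hydroxyl and should deliver H2 to the ring olefin from the face that carries CH2OH (also the face opposite to the pseudoaxial side chain), which places the new ring hydrogen cis to the quaternary methyl and gives the (R) methyl-bearing center; the chain olefins have no binding group and the tetrasubstituted olefin is too hindered (hydroxyl-directed homogeneous hydrogenation).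

Step 13
Reactants: 19 saturated ring alcohol
Product: 20 tert-butyl{[(2Z)-2-[(2S,3R,4R)-2-(iodomethyl)-3,4-dimethyl-3-[(3E,7E)-4,8,12-trimethyltrideca-3,7,11-trien-1-yl]cyclohexylidene]propyl]oxy}diphenylsilane
Conditions: I2, PPh3, imidazole, CH2Cl2, 0 °C → rt
Reagents that add atoms: iodine II
Why: Appel-type iodination of a primary alcohol by SN2 displacement of the oxyphosphonium group; the preformed phosphonium iodide does not add to the trisubstituted olefins.

Step 14
Reactants: 20 primary iodide
Product: 22 3-[(1S,2R,3R,6Z)-6-[1-(tert-butyldiphenylsilyloxy)propan-2-ylidene]-2,3-dimethyl-2-[(3E,7E)-4,8,12-trimethyltrideca-3,7,11-trien-1-yl]cyclohexyl]propan-1-ol, via alkyllithium 21 (not isolated)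
Conditions: t-BuLi (2.1 equiv), Et2O–pentane, −78 °C; then oxirane, BF3·OEt2, −78 °C
Reagents that add atoms: oxirane C1CO1
Why: Lithium–iodine exchange gives the primary alkyllithium, which opens BF3-activated oxirane and so adds the two missing carbons and the terminal hydroxyl in one operation (epoxide alkylation).

Step 15
Reactants: 22 silyl-protected hydroxypropyl compound
Product: 23 (2Z)-2-[(2S,3R,4R)-2-(3-hydroxypropyl)-3,4-dimethyl-3-[(3E,7E)-4,8,12-trimethyltrideca-3,7,11-trien-1-yl]cyclohexylidene]propan-1-ol
Conditions: TBAF, THF, 0 °C → rt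
Reagents that add atoms: none
Why: Fluoride cleavage of the silyl ether frees the allylic alcohol without affecting olefins or stereocenters.

Step 16
Reactants: 23 diol
Product: 24 (2Z)-2-[(2S,3R,4R)-2-(3-hydroxypropyl)-3,4-dimethyl-3-[(3E,7E)-4,8,12-trimethyltrideca-3,7,11-trien-1-yl]cyclohexylidene]propanal (target)
Conditions: MnO2 (activated, excess), CH2Cl2, rt
Reagents that add atoms: none
Why: MnO2 oxidises only the allylic alcohol and leaves the saturated primary alcohol, and the tetrasubstituted enal should keep the (Z) geometry set in step 9 (chemoselective allylic oxidation).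

**Compound list**
1 | but-2-yne | CC#CC | starting material
2 | (2Z)-2,3-bis(4,4,5,5-tetramethyl-1,3,2-dioxaborolan-2-yl)but-2-ene | C/C(B1OC(C)(C)C(C)(C)O1)=C(\C)B1OC(C)(C)C(C)(C)O1 | intermediate
3 | 4,4,5,5-tetramethyl-2-[(2E)-3-methylpenta-2,4-dien-2-yl]-1,3,2-dioxaborolane (boryl cis to vinyl) | C=C/C(C)=C(/C)B1OC(C)(C)C(C)(C)O1 | intermediate
4 | (3Z)-3,4-dimethylhexa-1,3,5-triene | C=C/C(C)=C(/C)C=C | intermediate
5 | (S)-2-methylglycidol, [(2S)-2-methyloxiran-2-yl]methanol | C[C@]1(CO)CO1 | starting material
6 | (R)-2-methyloxirane-2-carbaldehyde | C[C@]1(C=O)CO1 | intermediate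
7 | (S)-2-ethynyl-2-methyloxirane | C[C@]1(C#C)CO1 | intermediate
8 | methyl (S)-5-hydroxy-4-methylpenta-2,3-dienoate | COC(=O)C([H])=[C@@]=C(C)CO | intermediate
9 | methyl (S)-5-[(tert-butyldiphenylsilyl)oxy]-4-methylpenta-2,3-dienoate | COC(=O)C([H])=[C@@]=C(C)CO[Si](c1ccccc1)(c1ccccc1)C(C)(C)C | intermediate
10 | (5E)-6,10-dimethylundeca-5,9-dien-2-one (geranylacetone) | CC(=O)CC/C=C(\C)CCC=C(C)C | starting material
11 | diethyl (5E)-6,10-dimethylundeca-1,5,9-trien-2-yl phosphate | C=C(OP(=O)(OCC)OCC)CC/C=C(\C)CCC=C(C)C | intermediate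
12 | (5E)-6,10-dimethylundeca-5,9-dien-1-yne | C#CCC/C=C(\C)CCC=C(C)C | intermediate
13 | dimethyl[(1E,5E)-2,6,10-trimethylundeca-1,5,9-trien-1-yl]alumane | C[Al](C)/C=C(\C)CC/C=C(\C)CCC=C(C)C | intermediate
14 | (1E,5E)-1-iodo-2,6,10-trimethylundeca-1,5,9-triene | I/C=C(\C)CC/C=C(\C)CCC=C(C)C | intermediate
15 | methyl (1R,2S,6Z)-6-[1-(tert-butyldiphenylsilyloxy)propan-2-ylidene]-2,3-dimethyl-2-vinylcyclohex-3-ene-1-carboxylate | C=C[C@]1(C)C(C)=CC/C(=C(\C)CO[Si](c2ccccc2)(c2ccccc2)C(C)(C)C)[C@H]1C(=O)OC | intermediate
16 | [(1R,2S,6Z)-6-[1-(tert-butyldiphenylsilyloxy)propan-2-ylidene]-2,3-dimethyl-2-vinylcyclohex-3-en-1-yl]methanol | C=C[C@]1(C)C(C)=CC/C(=C(\C)CO[Si](c2ccccc2)(c2ccccc2)C(C)(C)C)[C@H]1CO | intermediate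
17 | 9-BBN adduct of 16: 9-borabicyclo[3.3.1]nonan-9-yl on the terminal carbon of the former vinyl group, and O-(9-borabicyclo[3.3.1]nonan-9-yl) borinate of the alcohol | C1CCC2CCCC1B2CC[C@]3(C)C(C)=CC/C(=C(\C)CO[Si](c4ccccc4)(c4ccccc4)C(C)(C)C)[C@H]3COB1C2CCCC1CCC2 | intermediate
18 | [(1R,2S,6Z)-6-[1-(tert-butyldiphenylsilyloxy)propan-2-ylidene]-2,3-dimethyl-2-[(3E,7E)-4,8,12-trimethyltrideca-3,7,11-trien-1-yl]cyclohex-3-en-1-yl]methanol | CC(C)=CCC/C(C)=C/CC/C(C)=C/CC[C@]1(C)C(C)=CC/C(=C(\C)CO[Si](c2ccccc2)(c2ccccc2)C(C)(C)C)[C@H]1CO | intermediate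
19 | [(1S,2R,3R,6Z)-6-[1-(tert-butyldiphenylsilyloxy)propan-2-ylidene]-2,3-dimethyl-2-[(3E,7E)-4,8,12-trimethyltrideca-3,7,11-trien-1-yl]cyclohexyl]methanol | CC(C)=CCC/C(C)=C/CC/C(C)=C/CC[C@]1(C)[C@H](C)CC/C(=C(\C)CO[Si](c2ccccc2)(c2ccccc2)C(C)(C)C)[C@H]1CO | intermediate
20 | tert-butyl{[(2Z)-2-[(2S,3R,4R)-2-(iodomethyl)-3,4-dimethyl-3-[(3E,7E)-4,8,12-trimethyltrideca-3,7,11-trien-1-yl]cyclohexylidene]propyl]oxy}diphenylsilane | CC(C)=CCC/C(C)=C/CC/C(C)=C/CC[C@]1(C)[C@H](C)CC/C(=C(\C)CO[Si](c2ccccc2)(c2ccccc2)C(C)(C)C)[C@H]1CI | intermediate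
21 | primary alkyllithium from 20 (CH2Li in place of CH2I) | CC(C)=CCC/C(C)=C/CC/C(C)=C/CC[C@]1(C)[C@H](C)CC/C(=C(\C)CO[Si](c2ccccc2)(c2ccccc2)C(C)(C)C)[C@H]1C[Li] | intermediate
22 | 3-[(1S,2R,3R,6Z)-6-[1-(tert-butyldiphenylsilyloxy)propan-2-ylidene]-2,3-dimethyl-2-[(3E,7E)-4,8,12-trimethyltrideca-3,7,11-trien-1-yl]cyclohexyl]propan-1-ol | CC(C)=CCC/C(C)=C/CC/C(C)=C/CC[C@]1(C)[C@H](C)CC/C(=C(\C)CO[Si](c2ccccc2)(c2ccccc2)C(C)(C)C)[C@H]1CCCO | intermediate
23 | (2Z)-2-[(2S,3R,4R)-2-(3-hydroxypropyl)-3,4-dimethyl-3-[(3E,7E)-4,8,12-trimethyltrideca-3,7,11-trien-1-yl]cyclohexylidene]propan-1-ol | CC(C)=CCC/C(C)=C/CC/C(C)=C/CC[C@]1(C)[C@H](C)CC/C(=C(\C)CO)[C@H]1CCCO | intermediate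
24 | (2Z)-2-[(2S,3R,4R)-2-(3-hydroxypropyl)-3,4-dimethyl-3-[(3E,7E)-4,8,12-trimethyltrideca-3,7,11-trien-1-yl]cyclohexylidene]propanal | CC(C)=CCC/C(C)=C/CC/C(C)=C/CC[C@]1(C)[C@H](C)CC/C(=C(\C)C=O)[C@H]1CCCO | target

**Totals and risks**

Total step count: 16. Longest linear sequence: 12 steps (5 → 24 through steps 3–6 and 9–16).

Steps most likely to fail:

1. Step 9. The diene terminus that becomes the quaternary carbon carries an inside (Z) vinyl group, so the s-cis geometry is poorly populated. The electron-rich triene may then be lost to Lewis-acid-induced oligomerization or to stepwise closure to a four-membered ring, and endo selectivity may erode. The fallback sets out from monovinyl boronate 3, isolated when step 2 is run with one equivalent of vinyl bromide. It is not a triene, is less electron-rich and tolerates heating. Thermal Diels–Alder reaction of 3 with 9 (toluene, 100 °C, BHT) should give the pinacolboryl analogue of 15 F1 (boryl inside, methyl outside, same endo and facial arguments). DIBAL-H (CH2Cl2, −78 °C) reduces the ester to the boronate alcohol F2. Vinyllithium (2.2 equiv, THF, −78 °C) forms the lithium alkoxide vinyl boronate complex F3, which is not isolated. I2 followed by NaOMe in MeOH induces 1,2-migration of the tertiary carbon with retention and anti elimination (Zweifel olefination), and the route is rejoined at 16.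

2. Step 12. At the pressure needed for a hydroxyl that sits one ring carbon beyond the allylic position, chemoselectivity may be lost through slow reduction of the three chain olefins, or conversion may stay incomplete. The fallback reduces the ring olefin before the polyene chain exists and sets out from 16. Iridium-catalysed hydroboration of the vinyl group with pinacolborane ([Ir(cod)Cl]2, dppe, HBpin, CH2Cl2; aqueous work-up) should give the primary pinacol boronate F4. Hydroxyl-directed hydrogenation with [Ir(cod)(PCy3)(py)]PF6 (H2 1 atm, CH2Cl2, 0 °C) gives the ring-saturated boronate F5, with only the hindered tetrasubstituted olefin as a competitor. Suzuki–Miyaura coupling of F5 with 14 (Pd(dppf)Cl2, Ba(OH)2, DMF–H2O, 50 °C) rejoins the route at 19.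

3. Step 14. The hindered primary alkyllithium may be protonated or lost by Wurtz-type coupling before it captures oxirane, and BF3 may start cation–olefin reactions of the polyene. The fallback reverses the polarity at this carbon and sets out from 19. Tf2O and 2,6-lutidine (CH2Cl2, −78 °C) give the primary triflate F6. Displacement with the lithium enolate of tert-butyl acetate (LDA, THF–DMPU, −78 → −20 °C) gives the tert-butyl ester F7. LiAlH4 (Et2O, 0 °C) reduces F7 and rejoins the route at 22.

Further compounds
F1 | step 9 | methyl 6-[(Z)-1-(tert-butyldiphenylsilyloxy)propan-2-ylidene]-2,3-dimethyl-2-(4,4,5,5-tetramethyl-1,3,2-dioxaborolan-2-yl)cyclohex-3-ene-1-carboxylate, boryl trans and methyl cis to the ester, configuration as in 15 | CC1(C)OB([C@]2(C)C(C)=CC/C(=C(\C)CO[Si](c3ccccc3)(c3ccccc3)C(C)(C)C)[C@H]2C(=O)OC)OC1(C)C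
F2 | step 9 | primary alcohol from F1 (CH2OH in place of CO2Me) | CC1(C)OB([C@]2(C)C(C)=CC/C(=C(\C)CO[Si](c3ccccc3)(c3ccccc3)C(C)(C)C)[C@H]2CO)OC1(C)C
F3 | step 9 | dilithium salt of the B-vinyl boronate complex of F2 (alkoxide and tetracoordinate borate) | [Li+].[Li+].C=C[B-]1(OC(C)(C)C(C)(C)O1)[C@]1(C)C(C)=CC/C(=C(\C)CO[Si](c2ccccc2)(c2ccccc2)C(C)(C)C)[C@H]1C[O-]
F4 | step 12 | analogue of 16 with 2-(4,4,5,5-tetramethyl-1,3,2-dioxaborolan-2-yl)ethyl in place of vinyl | CC1(C)OB(CC[C@]2(C)C(C)=CC/C(=C(\C)CO[Si](c3ccccc3)(c3ccccc3)C(C)(C)C)[C@H]2CO)OC1(C)C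
F5 | step 12 | ring-saturated analogue of F4 with the (R) methyl-bearing center of 19 | CC1(C)OB(CC[C@]2(C)[C@H](C)CC/C(=C(\C)CO[Si](c3ccccc3)(c3ccccc3)C(C)(C)C)[C@H]2CO)OC1(C)C
F6 | step 14 | trifluoromethanesulfonate of alcohol 19 | CC(C)=CCC/C(C)=C/CC/C(C)=C/CC[C@]1(C)[C@H](C)CC/C(=C(\C)CO[Si](c2ccccc2)(c2ccccc2)C(C)(C)C)[C@H]1COS(=O)(=O)C(F)(F)F
F7 | step 14 | tert-butyl 3-[(1S,2R,3R,6Z)-6-[1-(tert-butyldiphenylsilyloxy)propan-2-ylidene]-2,3-dimethyl-2-[(3E,7E)-4,8,12-trimethyltrideca-3,7,11-trien-1-yl]cyclohexyl]propanoate | CC(C)=CCC/C(C)=C/CC/C(C)=C/CC[C@]1(C)[C@H](C)CC/C(=C(\C)CO[Si](c2ccccc2)(c2ccccc2)C(C)(C)C)[C@H]1CCC(=O)OC(C)(C)C
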